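**Strategy.** The route rests on taking apart both phenolic C–O bonds of the benzene ring at once: the hydroxyl-bearing C2 and C3, which flank the ester-bearing C1, are read as one alkene of a 1,4-dihydrobenzoate. Catalytic osmylation of octadecyl cyclohexa-2,5-diene-1-carboxylate, a skipped diene whose two alkenes are mirror images of each other and whose C1 already carries the ester, installs the C2–O and C3–O bonds in a single syn addition and gives a cyclohexene diol. Birch reduction of benzoic acid and esterification with 1-octadecanol supply the diene; a double alcohol oxidation then lets the ring tautomerize to the catechol.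

Key step: step 3

Remark on the chemistry: the target has no stereocenter, so the diol of the key step is carried as a racemate and its configuration is irrelevant. Ring positions are quoted in target numbering (C1 = ester-bearing carbon). The systematic names used below, 5,6-dihydroxycyclohex-2-ene-1-carboxylate for the diol and 5,6-dioxocyclohex-2-ene-1-carboxylate for the derived dione, are the corrected locants for these structures.

Step 1
Reactants: 1 benzoic acid
Product: 3 cyclohexa-2,5-diene-1-carboxylic acid (1,4-dihydrobenzoic acid), via sodium cyclohexa-2,5-diene-1-carboxylate 2 (not isolated)
Conditions: Na (3.3 equiv), NH3 (l), EtOH, −78 → −33 °C; NH4Cl; then aq HCl to pH 4, 0 °C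
Reagents that add atoms: none
Why: Birch reduction; electron transfer to the benzoate followed by protonation at the ipso and para carbons, as directed by the electron-withdrawing carboxylate, should give the unconjugated 2,5-diene, and the NH4Cl quench removes alkoxide before it can move a double bond into conjugation; no stereocenter is formed.

Step 2
Reactants: 3 cyclohexa-2,5-diene-1-carboxylic acid; 4 1-octadecanol
Product: 6 octadecyl cyclohexa-2,5-diene-1-carboxylate, via O-acylisourea 5 (not isolated)
Conditions: DCC (1.1 equiv), DMAP (5 mol %), CH2Cl2, 0 °C → rt, argon
Reagents that add atoms: none
Why: Steglich esterification; the carbodiimide activates the acid as O-acylisourea 5 and catalytic DMAP passes the acyl group to the unhindered primary alcohol under near-neutral conditions at low temperature, which should leave the doubly allylic C1–H and the skipped diene in place; no stereocenter is formed.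

Step 3
Reactants: 6 octadecyl cyclohexa-2,5-diene-1-carboxylate
Product: 8 octadecyl (1S*,5S*,6R*)-5,6-dihydroxycyclohex-2-ene-1-carboxylate (racemic cis-diol on the ring face opposite the ester), via cyclic osmate ester 7 (not isolated)
Conditions: OsO4 (2 mol %), NMO (1.05 equiv), THF/t-BuOH/H2O, 0 °C → rt, argon
Reagents that add atoms: osmium tetroxide, O=[Os](=O)(=O)=O (catalytic carrier that delivers both oxygens); N-methylmorpholine N-oxide, C[N+]1([O-])CCOCC1 (terminal oxidant that refills the oxo ligands); water, O (hydrolysis of the osmate ester)
Why: OsO4 adds across one ring alkene in a concerted [3+2] cycloaddition to give cyclic osmate ester 7 of hexavalent osmium, water hydrolyses 7 to the diol, and NMO returns the metal to octavalent OsO4 (Upjohn dihydroxylation). The closest known reaction type is the catalytic mono-dihydroxylation of cyclohexa-1,4-dienes to cyclohex-4-ene-1,2-diols. No ring is closed: the five-membered osmate ring of 7 is transient and the product keeps only the carbocycle. Both oxygens come from one metal centre to the same face, which sets the C2 and C3 hydroxyls cis, and approach to the less hindered face of the nearly flat diene, opposite the C1 ester, fixes their relation to C1, which becomes stereogenic only because the mirror symmetry of 6 is broken; the achiral oxidant takes either enantiotopic alkene, so 8 is racemic. The selectivity that matters is one osmylation and not two, which should be secured by limiting NMO to about one equivalent, by the statistical advantage of two equivalent alkenes in 6 and by the greater crowding of the alkene that remains in 8. Regiochemistry is no issue because the two alkenes are symmetry-related, and the facial outcome is immaterial since C1, C2 and C3 all become sp2 in step 4.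

Step 4
Reactants: 8 octadecyl (1S*,5S*,6R*)-5,6-dihydroxycyclohex-2-ene-1-carboxylate
Product: 10 Gentiside E (octadecyl 2,3-dihydroxybenzoate), via ene-dione 9 (not isolated)
Conditions: (COCl)2 (2.2 equiv), DMSO (4.5 equiv), CH2Cl2, −78 °C; then Et3N (8 equiv), −78 °C → rt, argon
Reagents that add atoms: none
Why: Swern oxidation; DMSO activated by oxalyl chloride should oxidize both secondary carbinols to 1,2-diketone 9, a keto tautomer of the target, whose C1–H (flanked by ester, ketone and alkene) and C4–H2 enolize under the amine to give the aromatic catechol and erase all three stereocenters, as in the known conversion of cyclohex-4-ene-1,2-diols into catechols by activated-DMSO oxidation.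

**Compound list**

1 | benzoic acid | OC(=O)c1ccccc1 | starting material
2 | sodium cyclohexa-2,5-diene-1-carboxylate | [Na+].[O-]C(=O)C1C=CCC=C1 | intermediate (not isolated)
3 | cyclohexa-2,5-diene-1-carboxylic acid (1,4-dihydrobenzoic acid) | OC(=O)C1C=CCC=C1 | intermediate
4 | 1-octadecanol | CCCCCCCCCCCCCCCCCCO | starting material
5 | N,N'-dicyclohexyl-O-(cyclohexa-2,5-diene-1-carbonyl)isourea (O-acylisourea) | O=C(OC(=NC1CCCCC1)NC1CCCCC1)C1C=CCC=C1 | intermediate (not isolated)
6 | octadecyl cyclohexa-2,5-diene-1-carboxylate | CCCCCCCCCCCCCCCCCCOC(=O)C1C=CCC=C1 | intermediate
7 | cyclic dioxo-osmium glycolate (osmate ester of hexavalent osmium) bridging C2 and C3 on the face opposite the ester, racemic, one enantiomer drawn | CCCCCCCCCCCCCCCCCCOC(=O)[C@H]1C=CC[C@@H]2O[Os](=O)(=O)O[C@H]12 | intermediate (not isolated)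
8 | octadecyl (1S*,5S*,6R*)-5,6-dihydroxycyclohex-2-ene-1-carboxylate (racemic; hydroxyls cis to each other and trans to the ester; one enantiomer drawn) | CCCCCCCCCCCCCCCCCCOC(=O)[C@H]1C=CC[C@H](O)[C@@H]1O | intermediate
9 | octadecyl 5,6-dioxocyclohex-2-ene-1-carboxylate (ene-dione; C1 configurationally labile) | CCCCCCCCCCCCCCCCCCOC(=O)C1C=CCC(=O)C1=O | intermediate (not isolated)
10 | Gentiside E (octadecyl 2,3-dihydroxybenzoate) | CCCCCCCCCCCCCCCCCCOC(=O)c1cccc(O)c1O | target

**Step count:** 4 steps in total. Longest linear sequence: 4 steps (from benzoic acid 1).

**Steps most likely to fail**

Step 3. The osmylation may not stop after one alkene and run on to a tetraol, or the skipped diene may be lost beforehand through base-promoted migration of a double bond into conjugation or air-driven aromatization. The fallback sets out from 6 and comes back to the route at 9; it makes the two C–O bonds in separate events. Buffered mCPBA (1.0 equiv, NaHCO3, CH2Cl2, 0 °C) should epoxidize one alkene, expected on the face opposite the ester, to give octadecyl 7-oxabicyclo[4.1.0]hept-3-ene-2-carboxylate F1. Brief acid-catalysed hydrolysis (cat. HClO4, THF/H2O, 0 °C → rt) should open the oxirane with inversion, preferentially at the carbon remote from the ester, to the trans-diol octadecyl (1S*,5R*,6R*)-5,6-dihydroxycyclohex-2-ene-1-carboxylate F2. F2 differs from 8 only in configuration that is destroyed later, and under the conditions of step 4 it should be oxidized to ene-dione 9, which tautomerizes to 10.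

Step 4. The activated C2 oxygen sits beta to the ester next to an acidic C1–H, so beta-elimination may compete with oxidation and cost one oxygen. Residual activated DMSO may also alkylate the emerging catechol, and the catecholate may be oxidized by air during work-up. The fallback sets out from 8 and comes back at 10; it uses an oxidant that does not turn the hydroxyls into leaving groups and deliberately overshoots. Excess IBX (DMSO/THF, rt) should oxidize both carbinols, and the catechol formed by enolization is expected to be taken on to the ortho-quinone octadecyl 5,6-dioxocyclohexa-1,3-diene-1-carboxylate F3. Aqueous Na2S2O4 added to the same flask should reduce F3 to 10.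

Step 2. Acyl activation in the presence of DMAP may trigger loss of the acidic C1–H, leading to migration of a double bond into conjugation or to a ketene, and acyl migration to the N-acylurea may consume the acid. The fallback sets out from 3 and 4 and comes back at 6; it activates the alcohol and not the acid. Under Mitsunobu conditions (PPh3, DIAD, THF, 0 °C → rt) the carboxylate of 3 should displace the activated primary oxygen of 4 in an SN2 reaction, so no acyl-activated species is formed. This fallback makes no new compound (F0).

**Further compounds**

F1 | step 3 | octadecyl 7-oxabicyclo[4.1.0]hept-3-ene-2-carboxylate (racemic; oxirane oxygen trans to the ester) | CCCCCCCCCCCCCCCCCCOC(=O)[C@H]1C=CC[C@@H]2O[C@H]12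
F2 | step 3 | octadecyl (1S*,5R*,6R*)-5,6-dihydroxycyclohex-2-ene-1-carboxylate (racemic trans-diol) | CCCCCCCCCCCCCCCCCCOC(=O)[C@H]1C=CC[C@@H](O)[C@@H]1O
F3 | step 4 | octadecyl 5,6-dioxocyclohexa-1,3-diene-1-carboxylate (ortho-quinone) | CCCCCCCCCCCCCCCCCCOC(=O)C1=CC=CC(=O)C1=O
F0 | step 2 | none | none
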